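**Retrosynthetic overview**
1. Feature: ring B (C5–C10, drimane numbering), with C11 on C9 and C12 on C8, is the carbon pattern of a fully substituted phenol. Oxygen sits on C7, the methyl-bearing C10 is para to it, the ester C11 is on C9, the methyl C12 on C8, the C4 side chain on C5, and a removable bromine on C6.
2. Key disconnection C1–C10. Ring B is present first as the arene. Ring A closes second, by para C-alkylation of the phenoxide with the C1 tosylate, which creates quaternary C10 and turns the arene into the ring B dienone.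
3. Arene: methyl 2,6-dimethylbenzoate is brominated and α-arylated with methyl isobutyrate (C4 and its gem-dimethyl group). A second bromination and a C–O coupling install O7. Allylboration sets C3, and ozonolysis trims the chain to C2–C1.
4. After ring closure: hydrogenation gives 5α-H and removes bromine. The C7 ketone is converted to the enol triflate and then to C–H, leaving C6=C7. Deconjugative protonation sets 9α-H and C8=C12. The ester is reduced to the C11 alcohol.
5. Last disconnection C11–O: Mitsunobu etherification with umbelliferone (the coumarin rings are purchased), then desilylation.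

Key step: step 12

Assumption: drimane numbering (ring A C1–C5 and C10, ring B C5–C10, C11 on C9, C12 on C8) is also applied to the aromatic intermediates, and the allylborane derived from (+)-α-pinene is taken as a purchased solution.

**Step 1**
Reactants: 1 methyl 2,6-dimethylbenzoate
Product: 2 methyl 3-bromo-2,6-dimethylbenzoate
Conditions: Br2 (1.0 equiv), FeBr3 (5 mol %), CH2Cl2, 0 °C, dark
Reagents that add atoms: bromine, BrBr
Why: Electrophilic aromatic bromination, in which C3 is ortho to one methyl group, para to the other and meta to the ester, so all three substituents direct there, and one equivalent stops at the monobromide because the first halogen deactivates the ring.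

**Step 2**
Reactants: 2 methyl 3-bromo-2,6-dimethylbenzoate; 3 methyl isobutyrate
Product: 5 methyl 3-(1-methoxy-2-methyl-1-oxopropan-2-yl)-2,6-dimethylbenzoate, via lithium enolate 4 (not isolated)
Conditions: 3, LiNCy2, toluene, 0 °C; then 2, Pd(OAc)2 (cat.), P(t-Bu)3 (cat.), rt to 50 °C
Reagents that add atoms: methyl isobutyrate (3), COC(=O)C(C)C
Why: Palladium-catalysed α-arylation of an ester enolate (Buchwald–Hartwig type), in which the bulky electron-rich phosphine speeds reductive elimination to the quaternary benzylic carbon C4, while the ring ester, twisted out of plane between two methyl groups, resists Claisen attack and lateral deprotonation.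

**Step 3**
Reactants: 5 methyl 3-(1-methoxy-2-methyl-1-oxopropan-2-yl)-2,6-dimethylbenzoate
Product: 6 methyl 3-bromo-5-(1-methoxy-2-methyl-1-oxopropan-2-yl)-2,6-dimethylbenzoate
Conditions: Br2 (1.05 equiv), FeBr3 (5 mol %), CH2Cl2, 0 °C to rt, dark
Reagents that add atoms: bromine, BrBr
Why: Electrophilic aromatic bromination, in which the carbon that becomes C7 is ortho and para to the two methyl groups whereas the other free carbon (C6) is meta to both and shielded by the tert-alkyl group, so two separate brominations avoid any statistical monofunctionalisation of a symmetrical dibromide.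

**Step 4**
Reactants: 6 methyl 3-bromo-5-(1-methoxy-2-methyl-1-oxopropan-2-yl)-2,6-dimethylbenzoate
Product: 7 methyl 3-(benzyloxy)-5-(1-methoxy-2-methyl-1-oxopropan-2-yl)-2,6-dimethylbenzoate
Conditions: BnOH, [Pd(allyl)Cl]2 (cat.), RockPhos (cat.), Cs2CO3, toluene, 90 °C
Reagents that add atoms: benzyl alcohol, OCc1ccccc1
Why: Palladium-catalysed C–O cross-coupling of an aryl bromide with a primary alcohol (Buchwald–Hartwig etherification), which installs O7 already protected because the bulky biaryl phosphine favours C–O reductive elimination over β-hydride elimination, and both hindered esters tolerate the carbonate base.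

**Step 5**
Reactants: 7 methyl 3-(benzyloxy)-5-(1-methoxy-2-methyl-1-oxopropan-2-yl)-2,6-dimethylbenzoate
Product: 8 methyl 3-(benzyloxy)-2,6-dimethyl-5-(2-methyl-1-oxopropan-2-yl)benzoate
Conditions: i-Bu2AlH (1.1 equiv), CH2Cl2, −78 °C; aq. potassium sodium tartrate
Reagents that add atoms: none
Why: Partial ester reduction through a tetrahedral aluminium hemiacetal that is stable at −78 °C, in which the aliphatic ester reacts while the benzoate carbonyl is screened on both faces by its two ortho methyl groups.

**Step 6**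
Reactants: 8 methyl 3-(benzyloxy)-2,6-dimethyl-5-(2-methyl-1-oxopropan-2-yl)benzoate
Product: 10 methyl 3-(benzyloxy)-5-[(3S)-3-hydroxy-2-methylhex-5-en-2-yl]-2,6-dimethylbenzoate, via borinate ester 9 (not isolated)
Conditions: Ipc2B(allyl) derived from (+)-α-pinene, Et2O, −78 °C; then NaOH, H2O2, 0 °C to rt
Reagents that add atoms: B-allyldiisopinocampheylborane from (+)-α-pinene, C=CCB([C@@H]1C[C@@H]2C[C@H]([C@H]1C)C2(C)C)[C@@H]1C[C@@H]2C[C@H]([C@H]1C)C2(C)C
Why: Brown allylboration through a closed chair (Zimmerman–Traxler) transition state, in which the isopinocampheyl groups of this reagent enantiomer steer the allyl group onto one aldehyde face, as is known for α,α-dimethyl aldehydes, and set C3 as S.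

**Step 7**
Reactants: 10 methyl 3-(benzyloxy)-5-[(3S)-3-hydroxy-2-methylhex-5-en-2-yl]-2,6-dimethylbenzoate
Product: 11 methyl 3-(benzyloxy)-5-[(3S)-3-(tert-butyldimethylsilyloxy)-2-methylhex-5-en-2-yl]-2,6-dimethylbenzoate
Conditions: TBSOTf, 2,6-lutidine, CH2Cl2, 0 °C to rt
Reagents that add atoms: tert-butyldimethylsilyl triflate, CC(C)(C)[Si](C)(C)OS(=O)(=O)C(F)(F)F
Why: Silylation of a hindered secondary alcohol with the silyl triflate and a non-nucleophilic base, which does not touch the stereocentre and later prevents oxetane formation from C3–O and C1.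

**Step 8**
Reactants: 11 methyl 3-(benzyloxy)-5-[(3S)-3-(tert-butyldimethylsilyloxy)-2-methylhex-5-en-2-yl]-2,6-dimethylbenzoate
Product: 13 methyl 3-(benzyloxy)-5-[(3S)-3-(tert-butyldimethylsilyloxy)-5-hydroxy-2-methylpentan-2-yl]-2,6-dimethylbenzoate, via aldehyde 12 (not isolated)
Conditions: O3, CH2Cl2–MeOH, −78 °C, stopped at alkene consumption; then NaBH4, −78 °C to rt
Reagents that add atoms: ozone, [O-][O+]=O
Why: Ozonolysis with reductive work-up, in which the terminal alkene is by far the most ozone-reactive site and NaBH4 carries aldehyde 12 on to the primary alcohol at C1 without touching the hindered benzoate.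

**Step 9**
Reactants: 13 methyl 3-(benzyloxy)-5-[(3S)-3-(tert-butyldimethylsilyloxy)-5-hydroxy-2-methylpentan-2-yl]-2,6-dimethylbenzoate
Product: 14 methyl 3-(benzyloxy)-5-[(3S)-3-(tert-butyldimethylsilyloxy)-2-methyl-5-(tosyloxy)pentan-2-yl]-2,6-dimethylbenzoate
Conditions: TsCl, pyridine, CH2Cl2, 0 °C to rt
Reagents that add atoms: p-toluenesulfonyl chloride, Cc1ccc(cc1)S(=O)(=O)Cl
Why: Sulfonylation of the only free hydroxyl group, an unhindered primary alcohol.

**Step 10**
Reactants: 14 methyl 3-(benzyloxy)-5-[(3S)-3-(tert-butyldimethylsilyloxy)-2-methyl-5-(tosyloxy)pentan-2-yl]-2,6-dimethylbenzoate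
Product: 15 methyl 3-hydroxy-2,6-dimethyl-5-[(3S)-3-(tert-butyldimethylsilyloxy)-2-methyl-5-(tosyloxy)pentan-2-yl]benzoate
Conditions: H2 (1 atm), 10% Pd/C, EtOAc, rt
Reagents that add atoms: none
Why: Hydrogenolysis of the benzyl aryl ether, to which the tosylate, silyl ether and ester are inert.

**Step 11**
Reactants: 15 methyl 3-hydroxy-2,6-dimethyl-5-[(3S)-3-(tert-butyldimethylsilyloxy)-2-methyl-5-(tosyloxy)pentan-2-yl]benzoate
Product: 16 methyl 4-bromo-3-hydroxy-2,6-dimethyl-5-[(3S)-3-(tert-butyldimethylsilyloxy)-2-methyl-5-(tosyloxy)pentan-2-yl]benzoate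
Conditions: NBS (1.0 equiv), i-Pr2NH (cat.), CH2Cl2, 0 °C, dark
Reagents that add atoms: N-bromosuccinimide, O=C1CCC(=O)N1Br
Why: Amine-catalysed ortho-bromination of a phenol, in which C6 is the only ring carbon that still carries hydrogen and lies ortho to the hydroxyl group, and bromine taken up reversibly at the methyl-bearing C10 can migrate there.

**Step 12**
Reactants: 16 methyl 4-bromo-3-hydroxy-2,6-dimethyl-5-[(3S)-3-(tert-butyldimethylsilyloxy)-2-methyl-5-(tosyloxy)pentan-2-yl]benzoate
Product: 18 methyl 6-bromo-3β-(tert-butyldimethylsilyloxy)-7-oxodrima-5,8-dien-11-oate (10β-methyl), via potassium phenoxide 17 (not isolated)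
Conditions: KOt-Bu (1.0 equiv), t-BuOH–THF, 0.01 M, rt to 65 °C
Reagents that add atoms: none
Why: One equivalent of KOt-Bu, which leaves no free alkoxide for E2 or SN2 at the tosylate, converts 16 into phenoxide 17, whose para carbon C10 attacks C1 through its π face in an intramolecular SN2 displacement of tosylate, so the arene becomes the cross-conjugated cyclohexa-2,5-dienone of ring B. The closest known reaction type is the base-induced intramolecular para-alkylation of phenols carrying an ω-sulfonyloxyalkyl chain, that is aryl participation through the ring carbon next to the chain, which gives fused 4,4-disubstituted cyclohexadienones. Ring A (C10–C1–C2–C3–C4–C5) closes in the 6-exo-tet mode (enolendo type, allowed for six-membered rings) and is helped by the gem-dimethyl group at C4 (Thorpe–Ingold effect). The only new stereocentre, C10, is controlled by C3: in the chair-like transition state the C10 methyl must be axial because C9 has to stay in the plane of ring B, and the chair with the silyloxy group equatorial, which avoids a syn-axial contact with the departing sulfonate on C1, places methyl and oxygen on the same (β) face. The step needs C10 to react in preference to oxygen and C6: O-alkylation would require a strained meta-bridged ring and dilution suppresses the intermolecular version, while the bromine on C6 lowers the nucleophilicity of that carbon, closes the rearomatising path to a tetralol and would lead only to a less stable linearly conjugated α-bromodienone.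

**Step 13**
Reactants: 18 methyl 6-bromo-3β-(tert-butyldimethylsilyloxy)-7-oxodrima-5,8-dien-11-oate
Product: 20 methyl 3β-(tert-butyldimethylsilyloxy)-7-oxo-5α-drim-8-en-11-oate, via debrominated dienone 19 (not isolated)
Conditions: H2 (1 atm), 10% Pd/C, Et3N, EtOAc, rt
Reagents that add atoms: none
Why: Heterogeneous hydrogenation, in which the α-bromoenone C–Br bond is hydrogenolysed first and the then trisubstituted C5=C6 bond takes up hydrogen from the α face, opposite the axial 10β and 4β methyl groups, setting 5α-H (trans-decalin), while the tetrasubstituted ester-bearing C8=C9 bond adsorbs too poorly to react and Et3N prevents an acid-induced dienone–phenol rearrangement.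

**Step 14**
Reactants: 20 methyl 3β-(tert-butyldimethylsilyloxy)-7-oxo-5α-drim-8-en-11-oate
Product: 22 methyl 3β-(tert-butyldimethylsilyloxy)-7-(trifluoromethylsulfonyloxy)-5α-drima-6,8-dien-11-oate, via potassium dienolate 21 (not isolated)
Conditions: KN(SiMe3)2, THF, −78 °C; PhNTf2, −78 to 0 °C
Reagents that add atoms: N-phenylbis(trifluoromethanesulfonimide), O=S(=O)(N(c1ccccc1)S(=O)(=O)C(F)(F)F)C(F)(F)F
Why: Enol triflate synthesis by kinetic α′-deprotonation of the enone at C6 (C12–H is activated only vinylogously by the ester) and O-sulfonylation of cross-conjugated dienolate 21, with C5 untouched.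

**Step 15**
Reactants: 22 methyl 3β-(tert-butyldimethylsilyloxy)-7-(trifluoromethylsulfonyloxy)-5α-drima-6,8-dien-11-oate
Product: 23 methyl 3β-(tert-butyldimethylsilyloxy)-5α-drima-6,8-dien-11-oate
Conditions: Pd(OAc)2 (cat.), PPh3 (cat.), HCO2H, Et3N, DMF, 60 °C
Reagents that add atoms: none
Why: Palladium-catalysed formate reduction of an enol triflate (oxidative addition to zerovalent palladium, decarboxylation of formate, C–H reductive elimination), which replaces C7–O by C7–H and leaves the C6=C7 alkene.

**Step 16**
Reactants: 23 methyl 3β-(tert-butyldimethylsilyloxy)-5α-drima-6,8-dien-11-oate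
Product: 25 methyl 3β-(tert-butyldimethylsilyloxy)-5α,9α-H-drima-6,8(12)-dien-11-oate, via lithium trienolate 24 (not isolated)
Conditions: LiN(i-Pr)2, THF–DMPU, −78 °C; AcOH in THF, −78 °C
Reagents that add atoms: none
Why: Deconjugative protonation of an unsaturated ester, in which the amide base removes a proton from C12, the methyl group cis to the ester, and kinetic α-protonation of cross-conjugated enolate 24 at C9 occurs from the α face, anti to the pseudo-axial 10β-methyl group, giving 9α-H, the equatorial ester and the C8=C12 methylene.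

**Step 17**
Reactants: 25 methyl 3β-(tert-butyldimethylsilyloxy)-5α,9α-H-drima-6,8(12)-dien-11-oate
Product: 26 3β-(tert-butyldimethylsilyloxy)drima-6,8(12)-dien-11-ol
Conditions: i-Bu2AlH (2.5 equiv), CH2Cl2, −78 to 0 °C; aq. potassium sodium tartrate
Reagents that add atoms: none
Why: Reduction of the ester to the primary alcohol with a non-basic aluminium hydride, which should neither reconjugate nor epimerise the β,γ-unsaturated ester at C9.

**Step 18**
Reactants: 26 3β-(tert-butyldimethylsilyloxy)drima-6,8(12)-dien-11-ol; 27 umbelliferone (7-hydroxycoumarin)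
Product: 28 7-{[3β-(tert-butyldimethylsilyloxy)drima-6,8(12)-dien-11-yl]oxy}coumarin
Conditions: PPh3, DIAD, THF, 0 °C to rt
Reagents that add atoms: umbelliferone (27), O=c1ccc2ccc(O)cc2o1
Why: Mitsunobu etherification, in which the acidic phenol is alkylated on oxygen by the activated primary C11 alcohol under neutral conditions, so no stereocentre is involved and base-induced elimination toward C9 is avoided.

**Step 19**
Reactants: 28 7-{[3β-(tert-butyldimethylsilyloxy)drima-6,8(12)-dien-11-yl]oxy}coumarin
Product: 29 7-{[(3S,5R,9S,10S)-3-hydroxydrima-6,8(12)-dien-11-yl]oxy}coumarin (CNP0259618.2)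
Conditions: HF·pyridine, pyridine, THF, 0 °C to rt
Reagents that add atoms: none
Why: Fluoride-mediated cleavage of the silyl ether under buffered, weakly acidic conditions that spare the coumarin lactone, the aryl ether and the diene.

**Compound list**
1 | methyl 2,6-dimethylbenzoate | COC(=O)c1c(C)cccc1C | starting material
2 | methyl 3-bromo-2,6-dimethylbenzoate | COC(=O)c1c(C)ccc(Br)c1C | intermediate
3 | methyl isobutyrate | COC(=O)C(C)C | starting material
4 | lithium enolate of methyl isobutyrate (not isolated) | [Li+].COC([O-])=C(C)C | intermediate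
5 | methyl 3-(1-methoxy-2-methyl-1-oxopropan-2-yl)-2,6-dimethylbenzoate | COC(=O)c1c(C)ccc(C(C)(C)C(=O)OC)c1C | intermediate
6 | methyl 3-bromo-5-(1-methoxy-2-methyl-1-oxopropan-2-yl)-2,6-dimethylbenzoate | COC(=O)c1c(C)c(Br)cc(C(C)(C)C(=O)OC)c1C | intermediate
7 | methyl 3-(benzyloxy)-5-(1-methoxy-2-methyl-1-oxopropan-2-yl)-2,6-dimethylbenzoate | COC(=O)c1c(C)c(OCc2ccccc2)cc(C(C)(C)C(=O)OC)c1C | intermediate
8 | methyl 3-(benzyloxy)-2,6-dimethyl-5-(2-methyl-1-oxopropan-2-yl)benzoate | COC(=O)c1c(C)c(OCc2ccccc2)cc(C(C)(C)C=O)c1C | intermediate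
9 | diisopinocampheylborinate ester of alcohol 10 (not isolated) | COC(=O)c1c(C)c(OCc2ccccc2)cc(C(C)(C)[C@@H](OB([C@@H]2C[C@@H]3C[C@H]([C@H]2C)C3(C)C)[C@@H]2C[C@@H]3C[C@H]([C@H]2C)C3(C)C)CC=C)c1C | intermediate
10 | methyl 3-(benzyloxy)-5-[(3S)-3-hydroxy-2-methylhex-5-en-2-yl]-2,6-dimethylbenzoate | COC(=O)c1c(C)c(OCc2ccccc2)cc(C(C)(C)[C@@H](O)CC=C)c1C | intermediate
11 | methyl 3-(benzyloxy)-5-[(3S)-3-(tert-butyldimethylsilyloxy)-2-methylhex-5-en-2-yl]-2,6-dimethylbenzoate | COC(=O)c1c(C)c(OCc2ccccc2)cc(C(C)(C)[C@@H](O[Si](C)(C)C(C)(C)C)CC=C)c1C | intermediate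
12 | methyl 3-(benzyloxy)-5-[(3S)-3-(tert-butyldimethylsilyloxy)-2-methyl-5-oxopentan-2-yl]-2,6-dimethylbenzoate (not isolated) | COC(=O)c1c(C)c(OCc2ccccc2)cc(C(C)(C)[C@@H](O[Si](C)(C)C(C)(C)C)CC=O)c1C | intermediate
13 | methyl 3-(benzyloxy)-5-[(3S)-3-(tert-butyldimethylsilyloxy)-5-hydroxy-2-methylpentan-2-yl]-2,6-dimethylbenzoate | COC(=O)c1c(C)c(OCc2ccccc2)cc(C(C)(C)[C@@H](O[Si](C)(C)C(C)(C)C)CCO)c1C | intermediate
14 | methyl 3-(benzyloxy)-5-[(3S)-3-(tert-butyldimethylsilyloxy)-2-methyl-5-(tosyloxy)pentan-2-yl]-2,6-dimethylbenzoate | COC(=O)c1c(C)c(OCc2ccccc2)cc(C(C)(C)[C@@H](O[Si](C)(C)C(C)(C)C)CCOS(=O)(=O)c2ccc(C)cc2)c1C | intermediate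
15 | methyl 3-hydroxy-2,6-dimethyl-5-[(3S)-3-(tert-butyldimethylsilyloxy)-2-methyl-5-(tosyloxy)pentan-2-yl]benzoate | COC(=O)c1c(C)c(O)cc(C(C)(C)[C@@H](O[Si](C)(C)C(C)(C)C)CCOS(=O)(=O)c2ccc(C)cc2)c1C | intermediate
16 | methyl 4-bromo-3-hydroxy-2,6-dimethyl-5-[(3S)-3-(tert-butyldimethylsilyloxy)-2-methyl-5-(tosyloxy)pentan-2-yl]benzoate | Cc1c(O)c(Br)c(C(C)(C)[C@@H](O[Si](C)(C)C(C)(C)C)CCOS(=O)(=O)c2ccc(C)cc2)c(C)c1C(=O)OC | intermediate
17 | potassium phenoxide of 16 (not isolated) | [K+].Cc1c([O-])c(Br)c(C(C)(C)[C@@H](O[Si](C)(C)C(C)(C)C)CCOS(=O)(=O)c2ccc(C)cc2)c(C)c1C(=O)OC | intermediate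
18 | methyl 6-bromo-3β-(tert-butyldimethylsilyloxy)-7-oxodrima-5,8-dien-11-oate (10β-methyl cis to 3β-oxygen) | COC(=O)C1=C(C)C(=O)C(Br)=C2C(C)(C)[C@@H](O[Si](C)(C)C(C)(C)C)CC[C@]12C | intermediate
19 | methyl 3β-(tert-butyldimethylsilyloxy)-7-oxodrima-5,8-dien-11-oate (not isolated) | COC(=O)C1=C(C)C(=O)C=C2C(C)(C)[C@@H](O[Si](C)(C)C(C)(C)C)CC[C@]12C | intermediate
20 | methyl 3β-(tert-butyldimethylsilyloxy)-7-oxo-5α-drim-8-en-11-oate (trans-decalin) | COC(=O)C1=C(C)C(=O)C[C@H]2C(C)(C)[C@@H](O[Si](C)(C)C(C)(C)C)CC[C@]12C | intermediate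
21 | potassium 6,8-dien-7-olate of 20 (not isolated) | [K+].COC(=O)C1=C(C)C([O-])=C[C@H]2C(C)(C)[C@@H](O[Si](C)(C)C(C)(C)C)CC[C@]12C | intermediate
22 | methyl 3β-(tert-butyldimethylsilyloxy)-7-(trifluoromethylsulfonyloxy)-5α-drima-6,8-dien-11-oate | COC(=O)C1=C(C)C(OS(=O)(=O)C(F)(F)F)=C[C@H]2C(C)(C)[C@@H](O[Si](C)(C)C(C)(C)C)CC[C@]12C | intermediate
23 | methyl 3β-(tert-butyldimethylsilyloxy)-5α-drima-6,8-dien-11-oate | COC(=O)C1=C(C)C=C[C@H]2C(C)(C)[C@@H](O[Si](C)(C)C(C)(C)C)CC[C@]12C | intermediate
24 | lithium enolate of 23 with C9=C11, C8=C12 and C6=C7 (not isolated) | [Li+].COC([O-])=C1C(=C)C=C[C@H]2C(C)(C)[C@@H](O[Si](C)(C)C(C)(C)C)CC[C@]12C | intermediate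
25 | methyl 3β-(tert-butyldimethylsilyloxy)-5α,9α-H-drima-6,8(12)-dien-11-oate | C=C1C=C[C@H]2C(C)(C)[C@@H](O[Si](C)(C)C(C)(C)C)CC[C@]2(C)[C@H]1C(=O)OC | intermediate
26 | 3β-(tert-butyldimethylsilyloxy)-5α,9α-H-drima-6,8(12)-dien-11-ol | C=C1C=C[C@H]2C(C)(C)[C@@H](O[Si](C)(C)C(C)(C)C)CC[C@]2(C)[C@H]1CO | intermediate
27 | umbelliferone (7-hydroxycoumarin) | O=c1ccc2ccc(O)cc2o1 | starting material
28 | 7-{[3β-(tert-butyldimethylsilyloxy)-5α,9α-H-drima-6,8(12)-dien-11-yl]oxy}coumarin | C=C1C=C[C@H]2C(C)(C)[C@@H](O[Si](C)(C)C(C)(C)C)CC[C@]2(C)[C@H]1COc1ccc2ccc(=O)oc2c1 | intermediate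
29 | 7-{[(3S,5R,9S,10S)-3-hydroxydrima-6,8(12)-dien-11-yl]oxy}coumarin (3β-OH, 5α-H, 9α-H, 10β-methyl) | C=C1C=C[C@H]2C(C)(C)[C@@H](O)CC[C@]2(C)[C@H]1COc1ccc2ccc(=O)oc2c1 | target

Total step count: 19. Longest linear sequence: 19 steps (1 to 29). Compounds 3 and 27 enter as purchased building blocks.

**Steps most likely to fail**

Step 12 (key step). Three things may go wrong.
- Closure could run through the bromine-bearing C6 instead of C10.
- Base could eliminate the tosylate.
- The equatorial and axial silyloxy chairs could be poorly discriminated, giving poor facial selectivity at C10.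

The fallback moves activation from the nucleophile to the electrophile. It sets out from 16. A Finkelstein exchange (NaI, acetone, reflux) gives methyl 4-bromo-3-hydroxy-5-[(3S)-3-(tert-butyldimethylsilyloxy)-5-iodo-2-methylpentan-2-yl]-2,6-dimethylbenzoate F1. Silver triflate (AgOSO2CF3) with 2,6-di-tert-butylpyridine in CH2Cl2 then abstracts iodide while the neutral phenol ring participates through C10. Loss of the phenolic proton gives 18, where the route is rejoined. No free base is present, so elimination is removed. A bromine-bearing carbon of a neutral phenol is a very poor site for electrophilic attack. The later, more product-like transition state should also feel the chair preference more strongly.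

Step 13. The C8=C9 bond may be saturated in competition, hydrogen uptake at the doubly neopentyl C5=C6 bond may be sluggish, or hydrogen may be delivered to the β face. The fallback sets out from 18 and replaces surface hydrogenation by two separate mechanisms.
- Bromine is first removed alone by palladium-catalysed formate transfer (Pd(OAc)2, PPh3, HCO2H, Et3N, DMF, 50 °C), so that dienone 19 is isolated.
- Dienone 19 is then reduced by metal-hydride hydrogen-atom transfer (Mn(dpm)3 cat., PhSiH3, t-BuOOH, i-PrOH, rt).

This stepwise radical hydrogenation passes over tetrasubstituted alkenes and favours the thermodynamically preferred trans ring fusion. The route is rejoined at 20, and no compound outside the list is made (F0).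

Step 11. The electrophile may attack at the methyl-bearing para carbon C10, followed by benzylic oxidation. Alternatively there may be no substitution because the site lies between the hydroxyl group and a tert-alkyl group that is buttressed by the C10 methyl. The fallback changes the blocking atom to the smaller chlorine and delivers it by a different, hydroxyl-directed mechanism. It sets out from 15.
- SO2Cl2 with catalytic 2,2,6,6-tetramethylpiperidine in toluene at 0 °C chlorinates ortho, through an N-chloroamine hydrogen-bonded to the phenol. This gives methyl 4-chloro-3-hydroxy-2,6-dimethyl-5-[(3S)-3-(tert-butyldimethylsilyloxy)-2-methyl-5-(tosyloxy)pentan-2-yl]benzoate F2.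
- KOt-Bu under the conditions of step 12 forms the potassium phenoxide of the chlorophenol F3, which closes to methyl 6-chloro-3β-(tert-butyldimethylsilyloxy)-7-oxodrima-5,8-dien-11-oate F4.
- Hydrogenation under the conditions of step 13 removes chlorine and saturates C5=C6, and the route is rejoined at 20.

**Further compounds**
F1 | step 12 | methyl 4-bromo-3-hydroxy-5-[(3S)-3-(tert-butyldimethylsilyloxy)-5-iodo-2-methylpentan-2-yl]-2,6-dimethylbenzoate | Cc1c(O)c(Br)c(C(C)(C)[C@@H](O[Si](C)(C)C(C)(C)C)CCI)c(C)c1C(=O)OC
F0 | step 13 | none | none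
F2 | step 11 | methyl 4-chloro-3-hydroxy-2,6-dimethyl-5-[(3S)-3-(tert-butyldimethylsilyloxy)-2-methyl-5-(tosyloxy)pentan-2-yl]benzoate | Cc1c(O)c(Cl)c(C(C)(C)[C@@H](O[Si](C)(C)C(C)(C)C)CCOS(=O)(=O)c2ccc(C)cc2)c(C)c1C(=O)OC
F3 | step 11 | potassium phenoxide of the chlorophenol | [K+].Cc1c([O-])c(Cl)c(C(C)(C)[C@@H](O[Si](C)(C)C(C)(C)C)CCOS(=O)(=O)c2ccc(C)cc2)c(C)c1C(=O)OC
F4 | step 11 | methyl 6-chloro-3β-(tert-butyldimethylsilyloxy)-7-oxodrima-5,8-dien-11-oate | COC(=O)C1=C(C)C(=O)C(Cl)=C2C(C)(C)[C@@H](O[Si](C)(C)C(C)(C)C)CC[C@]12C
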